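**Retrosynthetic overview**
1. Target 29 comes from 28 by removal of three MOM groups (last step).
2. The C6 side chain comes from aryl bromide 21 and a vinyl/isopropenyl borate. One Pd-triggered 1,2-shift of the isopropenyl group from boron to carbon forms the Ar–CH2 bond, the CH–C(isopropenyl) bond and the 2″R centre; C–B then becomes C–OH.
3. Ring B and the 2S centre come from chromone 16 and aryl bromide 17 by enantioselective conjugate arylation.
4. Ring C (the pyranone) comes from salicylaldehyde 11 and ethynyl Grignard 12 (oxidation, 6-endo closure); 11 comes from phenol 8 by ortho-formylation.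
5. Ring A comes from resorcinol 1: MOM protection, C2 bromination, C5 hydroxylation, ortho-prenylation. Ring order: A (bought as the arene), C (step 7), B attached (step 8).

Assumption: the ligand antipodes named in steps 8 and 10 are the ones expected to give 2S and 2″R; if a model run shows the opposite sense, the mirror-image ligand is used.

**Step 1**
Reactants: 1 resorcinol
Product: 2 1,3-bis(methoxymethoxy)benzene
Conditions: NaH (2.2 equiv), MOMCl (2.2 equiv), DMF, 0 °C → rt
Reagents that add atoms: chloromethyl methyl ether (MOMCl), COCCl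
Why: Williamson-type O-alkylation of the bis-phenoxide gives the bis-MOM ether, which directs the next lithiation and is removable by mild acid at the end.

**Step 2**
Reactants: 2 1,3-bis(methoxymethoxy)benzene
Product: 4 2-bromo-1,3-bis(methoxymethoxy)benzene, via aryllithium 3 (not isolated)
Conditions: n-BuLi (1.1 equiv), THF, 0 °C, 1 h; then BrCl2C–CCl2Br (1.2 equiv), –78 °C → rt
Reagents that add atoms: 1,2-dibromo-1,1,2,2-tetrachloroethane, BrC(Cl)(Cl)C(Cl)(Cl)Br
Why: Directed ortho-metalation, in which the two OMOM groups cooperate to lithiate only the carbon between them, followed by electrophilic bromine transfer.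

**Step 3**
Reactants: 4 2-bromo-1,3-bis(methoxymethoxy)benzene
Product: 6 4-bromo-3,5-bis(methoxymethoxy)phenol, via arylboronate 5 (not isolated)
Conditions: [Ir(OMe)(cod)]2 (1.5 mol%), 4,4′-di-tert-butyl-2,2′-bipyridine (3 mol%), B2pin2 (0.6 equiv), THF, 80 °C; evaporate; Oxone (2KHSO5·KHSO4·K2SO4), acetone/H2O, rt
Reagents that add atoms: potassium peroxymonosulfate (active salt of Oxone), [K+].[O-]S(=O)(=O)OO
Why: Sterically controlled Ir-catalysed C–H borylation goes to the only C–H without an ortho substituent (para to Br), and oxidative C–B to C–O exchange then gives the phenol; the aryl bromide is inert to both.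

**Step 4**
Reactants: 6 4-bromo-3,5-bis(methoxymethoxy)phenol; 7 prenyl bromide (1-bromo-3-methylbut-2-ene)
Product: 8 4-bromo-3,5-bis(methoxymethoxy)-2-(3-methylbut-2-en-1-yl)phenol
Conditions: NaH (1.05 equiv), toluene, 0 °C; 7 (1.0 equiv), rt, 12 h
Reagents that add atoms: none
Why: Ortho-C-allylation of a sodium phenoxide as a tight ion pair in a non-polar solvent; the para position is blocked by Br and the two ortho carbons are equivalent, so one linear prenyl regioisomer forms.

**Step 5**
Reactants: 8 4-bromo-3,5-bis(methoxymethoxy)-2-(3-methylbut-2-en-1-yl)phenol; 9 paraformaldehyde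
Product: 11 5-bromo-2-hydroxy-4,6-bis(methoxymethoxy)-3-(3-methylbut-2-en-1-yl)benzaldehyde, via salicyl alcohol 10 (not isolated)
Conditions: MgCl2 (2 equiv), Et3N (4 equiv), (CH2O)n (6 equiv), MeCN, reflux
Reagents that add atoms: none
Why: Magnesium-mediated ortho-formylation (Casnati–Skattebøl): the magnesium phenoxide delivers formaldehyde to the only free ortho carbon, and the benzylic alkoxide is oxidised by hydride transfer to a second formaldehyde; non-acidic, so MOM and prenyl survive.

**Step 6**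
Reactants: 11 5-bromo-2-hydroxy-4,6-bis(methoxymethoxy)-3-(3-methylbut-2-en-1-yl)benzaldehyde; 12 ethynylmagnesium bromide
Product: 13 rac-1-[5-bromo-2-hydroxy-4,6-bis(methoxymethoxy)-3-(3-methylbut-2-en-1-yl)phenyl]prop-2-yn-1-ol
Conditions: 12 (2.5 equiv), THF, 0 °C → rt; sat. aq. NH4Cl
Reagents that add atoms: none
Why: Grignard 1,2-addition to the aldehyde after the first equivalent deprotonates the phenol; the carbinol centre is racemic and is destroyed in the next step.

**Step 7**
Reactants: 13 rac-1-[5-bromo-2-hydroxy-4,6-bis(methoxymethoxy)-3-(3-methylbut-2-en-1-yl)phenyl]prop-2-yn-1-ol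
Product: 16 6-bromo-5,7-bis(methoxymethoxy)-8-(3-methylbut-2-en-1-yl)-4H-chromen-4-one, via ynone 14 (not isolated), via enaminone 15 (not isolated)
Conditions: MnO2 (10 equiv), CH2Cl2, rt; filter; Et2NH (1.5 equiv), EtOH, rt; then AcOH (cat.), 60 °C
Reagents that add atoms: none
Why: MnO2 oxidation of the benzylic propargylic alcohol, aza-Michael addition of diethylamine to the ynone, then addition–elimination by the phenol at the β-carbon, which fixes 6-endo closure to the chromone and excludes the aurone-type 5-exo product.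

**Step 8**
Reactants: 16 6-bromo-5,7-bis(methoxymethoxy)-8-(3-methylbut-2-en-1-yl)-4H-chromen-4-one; 17 1-bromo-4-(methoxymethoxy)benzene
Product: 21 (2S)-6-bromo-5,7-bis(methoxymethoxy)-2-[4-(methoxymethoxy)phenyl]-8-(3-methylbut-2-en-1-yl)-2,3-dihydro-4H-chromen-4-one, via aryllithium 18 (not isolated), via lithium arylborate 19 (not isolated), via arylboronic acid 20 (not isolated)
Conditions: 17 (1.6 equiv), n-BuLi, THF, –78 °C; B(OiPr)3, –78 °C → rt; 1 M HCl to pH 6, extract, concentrate; then 16, Pd(OCOCF3)2 (5 mol%), (R)-t-BuPyOx (6 mol%), NH4PF6 (30 mol%), H2O (5 equiv), ClCH2CH2Cl, 60 °C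
Reagents that add atoms: none
Why: Bromine–lithium exchange and borylation give the boronic acid, and a base-free asymmetric conjugate addition catalysed by divalent palladium with the chiral pyridine–oxazoline ligand delivers the aryl group to one face of C2 (2S set by the ligand); no zerovalent palladium or base is present, so the C6–Br bond and the new centre are untouched.

**Step 9**
Reactants: 22 isopropenylmagnesium bromide
Product: 24 4,4,5,5-tetramethyl-2-(prop-1-en-2-yl)-1,3,2-dioxaborolane, via alkoxyborate 23 (not isolated)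
Conditions: 2-isopropoxy-4,4,5,5-tetramethyl-1,3,2-dioxaborolane (1.0 equiv), THF, –78 °C → rt; 1 M HCl; distil
Reagents that add atoms: 2-isopropoxy-4,4,5,5-tetramethyl-1,3,2-dioxaborolane, CC(C)OB1OC(C)(C)C(C)(C)O1
Why: Borylation of a Grignard reagent: addition to the alkoxyboronate and loss of isopropoxide on acidic work-up give the alkoxide-free, halide-free boronic ester needed for the next step.

**Step 10**
Reactants: 21 (2S)-6-bromo-5,7-bis(methoxymethoxy)-2-[4-(methoxymethoxy)phenyl]-8-(3-methylbut-2-en-1-yl)-2,3-dihydro-4H-chromen-4-one; 24 4,4,5,5-tetramethyl-2-(prop-1-en-2-yl)-1,3,2-dioxaborolane; 25 vinylmagnesium bromide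
Product: 28 (2S)-6-[(2R)-2-hydroxy-3-methylbut-3-en-1-yl]-5,7-bis(methoxymethoxy)-2-[4-(methoxymethoxy)phenyl]-8-(3-methylbut-2-en-1-yl)-2,3-dihydro-4H-chromen-4-one, via borate complex 26 (not isolated), via allylboronate 27 (not isolated)
Conditions: 24 (1.4 equiv), 25 (1.3 equiv), THF, 0 °C → rt, 30 min; NaOTf (2.6 equiv); then 21 (1.0 equiv), Pd(OAc)2 (3 mol%), (Sp,Sp)-MandyPhos (3.6 mol%), THF, 60 °C, 16 h; then aq. NaHCO3, 30% H2O2, 0 °C → rt
Reagents that add atoms: hydrogen peroxide, OO
Why: Proposed new method: a Pd/MandyPhos conjunctive cross-coupling run for the first time on a 2,6-bis(alkoxy)aryl bromide that carries a base-labile flavanone, using a mixed vinyl/isopropenyl borate made from a Grignard reagent — zerovalent palladium inserts into the C6–Br bond (NaOTf removes bromide and frees a coordination site), the unsubstituted vinyl group of 26 binds the cationic divalent arylpalladium, the isopropenyl carbon then undergoes the stereodetermining 1,2-metalate shift from boron to the adjacent carbon anti to palladium, and C(sp2)–C(sp3) reductive elimination (favoured by the two ortho substituents) gives allylboronate 27, whose C–B bond is oxidised with retention to the 2R alcohol; the ligand alone sets the new centre because C2 is remote, and 24 is kept in excess over 25 so no free Grignard reagent or alkoxide reaches the ketone; closest known reaction type: enantioselective conjunctive cross-coupling of bis(alkenyl)borates with unhindered aryl triflates and of Grignard-derived borates with aryl bromides in the presence of NaOTf.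

**Step 11**
Reactants: 28 (2S)-6-[(2R)-2-hydroxy-3-methylbut-3-en-1-yl]-5,7-bis(methoxymethoxy)-2-[4-(methoxymethoxy)phenyl]-8-(3-methylbut-2-en-1-yl)-2,3-dihydro-4H-chromen-4-one
Product: 29 (2S)-5,7-dihydroxy-6-[(2R)-2-hydroxy-3-methylbut-3-en-1-yl]-2-(4-hydroxyphenyl)-8-(3-methylbut-2-en-1-yl)-2,3-dihydro-4H-chromen-4-one
Conditions: HCl (1.25 M in MeOH), 40 °C, monitored and stopped at full conversion
Reagents that add atoms: none
Why: Acid-catalysed acetal methanolysis removes the three aryl MOM ethers under conditions that prenylated flavanones tolerate; no base is present, so C2 does not epimerise, and the allylic alcohol is inductively deactivated toward ionisation.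

**Compound list**
1 | resorcinol | Oc1cccc(O)c1 | starting material
2 | 1,3-bis(methoxymethoxy)benzene | COCOc1cccc(OCOC)c1 | intermediate
3 | [2,6-bis(methoxymethoxy)phenyl]lithium | COCOc1cccc(OCOC)c1[Li] | intermediate
4 | 2-bromo-1,3-bis(methoxymethoxy)benzene | COCOc1cccc(OCOC)c1Br | intermediate
5 | 2-[4-bromo-3,5-bis(methoxymethoxy)phenyl]-4,4,5,5-tetramethyl-1,3,2-dioxaborolane | COCOc1cc(B2OC(C)(C)C(C)(C)O2)cc(OCOC)c1Br | intermediate
6 | 4-bromo-3,5-bis(methoxymethoxy)phenol | COCOc1cc(O)cc(OCOC)c1Br | intermediate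
7 | prenyl bromide (1-bromo-3-methylbut-2-ene) | CC(C)=CCBr | starting material
8 | 4-bromo-3,5-bis(methoxymethoxy)-2-(3-methylbut-2-en-1-yl)phenol | COCOc1cc(O)c(CC=C(C)C)c(OCOC)c1Br | intermediate
9 | paraformaldehyde (formaldehyde) | C=O | starting material
10 | 4-bromo-2-(hydroxymethyl)-3,5-bis(methoxymethoxy)-6-(3-methylbut-2-en-1-yl)phenol (magnesium salt in the flask) | OCc1c(O)c(CC=C(C)C)c(OCOC)c(Br)c1OCOC | intermediate
11 | 5-bromo-2-hydroxy-4,6-bis(methoxymethoxy)-3-(3-methylbut-2-en-1-yl)benzaldehyde | O=Cc1c(O)c(CC=C(C)C)c(OCOC)c(Br)c1OCOC | intermediate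
12 | ethynylmagnesium bromide | C#C[Mg]Br | starting material
13 | rac-1-[5-bromo-2-hydroxy-4,6-bis(methoxymethoxy)-3-(3-methylbut-2-en-1-yl)phenyl]prop-2-yn-1-ol | C#CC(O)c1c(O)c(CC=C(C)C)c(OCOC)c(Br)c1OCOC | intermediate
14 | 1-[5-bromo-2-hydroxy-4,6-bis(methoxymethoxy)-3-(3-methylbut-2-en-1-yl)phenyl]prop-2-yn-1-one | C#CC(=O)c1c(O)c(CC=C(C)C)c(OCOC)c(Br)c1OCOC | intermediate
15 | (E)-1-[5-bromo-2-hydroxy-4,6-bis(methoxymethoxy)-3-(3-methylbut-2-en-1-yl)phenyl]-3-(diethylamino)prop-2-en-1-one | CCN(CC)/C=C/C(=O)c1c(O)c(CC=C(C)C)c(OCOC)c(Br)c1OCOC | intermediate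
16 | 6-bromo-5,7-bis(methoxymethoxy)-8-(3-methylbut-2-en-1-yl)-4H-chromen-4-one | O=c1ccoc2c(CC=C(C)C)c(OCOC)c(Br)c(OCOC)c12 | intermediate
17 | 1-bromo-4-(methoxymethoxy)benzene | COCOc1ccc(Br)cc1 | starting material
18 | [4-(methoxymethoxy)phenyl]lithium | COCOc1ccc([Li])cc1 | intermediate
19 | lithium triisopropoxy[4-(methoxymethoxy)phenyl]borate | [Li+].COCOc1ccc(cc1)[B-](OC(C)C)(OC(C)C)OC(C)C | intermediate
20 | [4-(methoxymethoxy)phenyl]boronic acid | COCOc1ccc(cc1)B(O)O | intermediate
21 | (2S)-6-bromo-5,7-bis(methoxymethoxy)-2-[4-(methoxymethoxy)phenyl]-8-(3-methylbut-2-en-1-yl)-2,3-dihydro-4H-chromen-4-one | Brc1c(OCOC)c(CC=C(C)C)c2c(c1OCOC)C(=O)C[C@@H](c1ccc(OCOC)cc1)O2 | intermediate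
22 | isopropenylmagnesium bromide | CC(=C)[Mg]Br | starting material
23 | bromomagnesium isopropoxy(prop-1-en-2-yl)(pinacolato)borate | CC(=C)[B-]1(OC(C)C)OC(C)(C)C(C)(C)O1.[Mg+]Br | intermediate
24 | 4,4,5,5-tetramethyl-2-(prop-1-en-2-yl)-1,3,2-dioxaborolane | CC(=C)B1OC(C)(C)C(C)(C)O1 | intermediate
25 | vinylmagnesium bromide | C=C[Mg]Br | starting material
26 | bromomagnesium ethenyl(prop-1-en-2-yl)(pinacolato)borate | C=C[B-]1(C(C)=C)OC(C)(C)C(C)(C)O1.[Mg+]Br | intermediate
27 | (2S)-5,7-bis(methoxymethoxy)-2-[4-(methoxymethoxy)phenyl]-8-(3-methylbut-2-en-1-yl)-6-[(2R)-3-methyl-2-(4,4,5,5-tetramethyl-1,3,2-dioxaborolan-2-yl)but-3-en-1-yl]-2,3-dihydro-4H-chromen-4-one | C=C(C)[C@H](B1OC(C)(C)C(C)(C)O1)Cc1c(OCOC)c(CC=C(C)C)c2c(c1OCOC)C(=O)C[C@@H](c1ccc(OCOC)cc1)O2 | intermediate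
28 | (2S)-6-[(2R)-2-hydroxy-3-methylbut-3-en-1-yl]-5,7-bis(methoxymethoxy)-2-[4-(methoxymethoxy)phenyl]-8-(3-methylbut-2-en-1-yl)-2,3-dihydro-4H-chromen-4-one | C=C(C)[C@H](O)Cc1c(OCOC)c(CC=C(C)C)c2c(c1OCOC)C(=O)C[C@@H](c1ccc(OCOC)cc1)O2 | intermediate
29 | (2S)-5,7-dihydroxy-6-[(2R)-2-hydroxy-3-methylbut-3-en-1-yl]-2-(4-hydroxyphenyl)-8-(3-methylbut-2-en-1-yl)-2,3-dihydro-4H-chromen-4-one | C=C(C)[C@H](O)Cc1c(O)c(CC=C(C)C)c2c(c1O)C(=O)C[C@@H](c1ccc(O)cc1)O2 | target

**Step count**
Total: 11 steps. Longest linear sequence: 10 steps (1–8, 10, 11); step 9 is a one-step side branch.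

**Three steps most likely to fail, with fallbacks**

Step 10 (the proposed new step). The hindered C6–Br bond may add slowly to palladium, direct Suzuki-type transfer of a vinyl or isopropenyl group may compete with the 1,2-shift, or the selectivity may be low. The fallback uses known reactions, sets out from 21 and comes back at 28. Suzuki–Miyaura vinylation of 21 with potassium vinyltrifluoroborate (PdCl2(dppf), Et3N, n-PrOH, 80 °C) gives (2S)-6-ethenyl-5,7-bis(methoxymethoxy)-2-[4-(methoxymethoxy)phenyl]-8-(3-methylbut-2-en-1-yl)-2,3-dihydro-4H-chromen-4-one F5. Aldehyde-selective Wacker oxidation of the styrene (PdCl2(MeCN)2, benzoquinone, t-BuOH/H2O, 85 °C; the trisubstituted prenyl alkene does not react) gives the arylacetaldehyde F6. A catalytic asymmetric Nozaki–Hiyama–Kishi addition of 2-bromopropene (CrCl2 and NiCl2 as catalysts, chiral sulfonamide–oxazoline ligand, Mn, Cp2ZrCl2, MeCN, rt) attacks only the aldehyde, not the ring ketone, and gives the 2″R alcohol 28.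

Step 8. The electron-rich, 5-alkoxy-substituted chromone may react slowly or with modest enantioselectivity. The fallback sets out from 16 (with crude 20) and comes back at 21. The aryl group is added without asymmetric induction under the more active achiral catalyst [Rh(OH)(cod)]2 (dioxane/H2O, 50 °C) to give the racemic flavanone F3. Kinetic resolution by asymmetric transfer hydrogenation (RuCl(p-cymene)(TsDPEN), HCO2H/Et3N, rt, about 50% conversion, catalyst antipode that reduces the 2R ketone faster) leaves 21 (2S) unreduced and converts the 2R half into the cis-flavan-4-ol F4, which is removed by chromatography.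

Step 4. Direct C-prenylation may give O-alkylation, double alkylation or low conversion. The fallback sets out from 6 and comes back at 8. O-Alkylation of 6 with 3-chloro-3-methylbut-1-yne (DBU, CuCl2 as catalyst, MeCN, 0 °C) gives the 1,1-dimethylpropargyl ether F1. Semihydrogenation (H2, Pd/CaCO3 poisoned with Pb(OAc)2, quinoline, EtOAc) gives the 1,1-dimethylallyl ether F2. Heating (toluene, 110 °C) triggers the aromatic Claisen rearrangement to either of the two equivalent ortho carbons and delivers 8 with the linear prenyl group.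

**Further compounds**
F1 | step 4 | 2-bromo-1,3-bis(methoxymethoxy)-5-[(2-methylbut-3-yn-2-yl)oxy]benzene | COCOc1cc(OC(C)(C)C#C)cc(OCOC)c1Br
F2 | step 4 | 2-bromo-1,3-bis(methoxymethoxy)-5-[(2-methylbut-3-en-2-yl)oxy]benzene | COCOc1cc(OC(C)(C)C=C)cc(OCOC)c1Br
F3 | step 8 | rac-6-bromo-5,7-bis(methoxymethoxy)-2-[4-(methoxymethoxy)phenyl]-8-(3-methylbut-2-en-1-yl)-2,3-dihydro-4H-chromen-4-one | Brc1c(OCOC)c(CC=C(C)C)c2c(c1OCOC)C(=O)CC(c1ccc(OCOC)cc1)O2
F4 | step 8 | (2R,4R)-6-bromo-5,7-bis(methoxymethoxy)-2-[4-(methoxymethoxy)phenyl]-8-(3-methylbut-2-en-1-yl)-3,4-dihydro-2H-chromen-4-ol | O[C@@H]1C[C@H](c2ccc(OCOC)cc2)Oc2c(CC=C(C)C)c(OCOC)c(Br)c(OCOC)c12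
F5 | step 10 | (2S)-6-ethenyl-5,7-bis(methoxymethoxy)-2-[4-(methoxymethoxy)phenyl]-8-(3-methylbut-2-en-1-yl)-2,3-dihydro-4H-chromen-4-one | C=Cc1c(OCOC)c(CC=C(C)C)c2c(c1OCOC)C(=O)C[C@@H](c1ccc(OCOC)cc1)O2
F6 | step 10 | 2-[(2S)-5,7-bis(methoxymethoxy)-2-[4-(methoxymethoxy)phenyl]-8-(3-methylbut-2-en-1-yl)-4-oxo-2,3-dihydro-4H-chromen-6-yl]acetaldehyde | O=CCc1c(OCOC)c(CC=C(C)C)c2c(c1OCOC)C(=O)C[C@@H](c1ccc(OCOC)cc1)O2
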